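**Plan**

- Numbering used throughout: C1 quaternary C–CH3, C2 CHOH, C3 CH2, C4 C(OH)(i-Pr), C5 ring-fusion CH, C6 CH–OCOAr, C7=C8(CH3), C9 C=O, C10 CH2 (five-membered ring C1–C5; seven-membered ring C1, C5–C10).
- Retrosynthesis: the C6–O acyl bond, the C7=C8 unsaturation and the C5–H/C6–O pair (syn hydration of C5=C6) are removed first. This exposes, in the seven-membered ring, the γ,δ-unsaturated ketone C9(=O)–C10–C1(quaternary)–C5=C6.
- That array is a Claisen retron: cutting C1–C10 and re-forming C6–O gives a 2-methylene-oxolane (O–C9(=C10)–C8–C7–C6) whose C6 carries the tetrasubstituted cyclopentene C5=C1(CH3). Then C9=C10 (lactone methylenation), C6–C7 (allylation of a cyclopentenecarbaldehyde) and C5=C1 (aldol) are cut.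
- Forward order of rings: cyclopentene (ozonolysis/aldol ring contraction of a terpinen-4-ol-derived cyclohexene), then the γ-lactone/oxolane, then the seven-membered ring by [3,3] ring expansion, which also creates quaternary C1.
- Stereochemistry: C4 from (S)-terpinen-4-ol; C2 by catalyst-controlled CBS reduction; a temporary C6 carbinol centre by catalyst-controlled allylation, relayed suprafacially to C1 in the Claisen step; C5 and C6 together by hydroboration anti to the C1 methyl.

Key step: step 10

Remark: commercial (S)-(+)-terpinen-4-ol is assumed enantiomerically pure; C8 and C9 are temporary stereocentres (both end as sp2 carbons), so 15–27 are drawn as the expected major C8 epimer and the C9 carbinols 18–26 are carried as epimer mixtures. "Lower face" means the face of the five-membered ring that bears the C2 and C4 oxygens; "upper face" the one that bears the isopropyl group.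

**Step 1**
Reactants: 1 (S)-(+)-terpinen-4-ol
Product: 2 (S)-terpinen-4-ol triethylsilyl ether
Conditions: TESOTf, 2,6-lutidine, CH2Cl2, −78 → 0 °C
Reagents that add atoms: triethylsilyl triflate, CC[Si](CC)(CC)OS(=O)(=O)C(F)(F)F
Why: Silyl triflate/lutidine silylation of a tertiary alcohol should proceed without touching the C4 stereocentre taken from the chiral pool.

**Step 2**
Reactants: 2 (S)-terpinen-4-ol triethylsilyl ether
Product: 4 (R)-2-methyl-5-(propan-2-yl)-5-(triethylsilyloxy)cyclohex-2-en-1-one, via allylic alcohol epimers 3 (not isolated)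
Conditions: SeO2 (20 mol %), t-BuOOH, CH2Cl2, rt; then Dess–Martin periodinane, CH2Cl2, rt
Reagents that add atoms: tert-butyl hydroperoxide, CC(C)(C)OO
Why: SeO2/t-BuOOH allylic oxidation (ene reaction then [2,3] shift) should functionalise the ring CH2 next to the more substituted alkene carbon, and Dess–Martin oxidation converges both carbinol epimers and any enone already formed on 4.

**Step 3**
Reactants: 4 (R)-2-methyl-5-(propan-2-yl)-5-(triethylsilyloxy)cyclohex-2-en-1-one
Product: 5 (1R,5R)-2-methyl-5-(propan-2-yl)-5-(triethylsilyloxy)cyclohex-2-en-1-ol (1-OH cis to 5-OSiEt3)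
Conditions: (S)-2-methyl-CBS-oxazaborolidine (20 mol %), catecholborane, toluene, −78 °C
Reagents that add atoms: none
Why: Corey–Bakshi–Shibata reduction, in which the α-methylalkenyl arm acts as the large group, so the (S)-catalyst should deliver hydride to give the (R)-carbinol (future C2, cis to the C4 oxygen) under catalyst control.

**Step 4**
Reactants: 5 (1R,5R)-2-methyl-5-(propan-2-yl)-5-(triethylsilyloxy)cyclohex-2-en-1-ol
Product: 6 (1R,5R)-1-(tert-butyldimethylsilyloxy)-2-methyl-5-(propan-2-yl)-5-(triethylsilyloxy)cyclohex-2-ene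
Conditions: TBSCl, imidazole, DMF, rt
Reagents that add atoms: tert-butyldimethylsilyl chloride, CC(C)(C)[Si](C)(C)Cl
Why: Imidazole-promoted silylation of a secondary allylic alcohol is routine and leaves the carbinol configuration unchanged.

**Step 5**
Reactants: 6 (1R,5R)-1-(tert-butyldimethylsilyloxy)-2-methyl-5-(propan-2-yl)-5-(triethylsilyloxy)cyclohex-2-ene
Product: 8 (3S,5R)-5-(tert-butyldimethylsilyloxy)-6-oxo-3-(propan-2-yl)-3-(triethylsilyloxy)heptanal, via secondary ozonide 7 (not isolated)
Conditions: O3, CH2Cl2, −78 °C; then PPh3, −78 °C → rt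
Reagents that add atoms: ozone, [O-][O+]=O
Why: Ozonolysis with reductive work-up should cleave the only C=C bond to the methyl ketone and the aldehyde while both silyl ethers stay inert.

**Step 6**
Reactants: 8 (3S,5R)-5-(tert-butyldimethylsilyloxy)-6-oxo-3-(propan-2-yl)-3-(triethylsilyloxy)heptanal
Product: 10 (3R,5R)-3-(tert-butyldimethylsilyloxy)-2-methyl-5-(propan-2-yl)-5-(triethylsilyloxy)cyclopent-1-ene-1-carbaldehyde, via aldol adduct 9 (not isolated)
Conditions: Bn2NH·CF3CO2H (20 mol %), benzene, 50 °C
Reagents that add atoms: none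
Why: Amine-salt-catalysed intramolecular aldol condensation (the aldehyde enamine adds to the methyl ketone to close the five-membered ring, then dehydration), the classical keto-aldehyde to cyclopentenecarbaldehyde ring contraction; the mild salt should limit β-elimination of the C4 siloxy group and epimerisation at C2.

**Step 7**
Reactants: 10 (3R,5R)-3-(tert-butyldimethylsilyloxy)-2-methyl-5-(propan-2-yl)-5-(triethylsilyloxy)cyclopent-1-ene-1-carbaldehyde; 11 ethyl 2-(bromomethyl)acrylate
Product: 14 (S)-5-(cyclopentenyl)-3-methylideneoxolan-2-one (α-methylene-γ-lactone; new centre C6 = S), via trimethylsilyl ether 12 (not isolated), via hydroxy ester 13 (not isolated)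
Conditions: CrCl2 (10 mol %), chiral carbazole bis(oxazoline) ligand (12 mol %, antipode giving Si-face addition), i-Pr2NEt (30 mol %), Mn powder, TMSCl, THF, rt; then PPTS (cat.), MeOH, rt
Reagents that add atoms: none
Why: Catalytic asymmetric Nozaki–Hiyama–Kishi-type 2-(alkoxycarbonyl)allylation, a known entry to α-methylene-γ-butyrolactones; the ligand antipode that sends the allyl unit to the Si face of the formyl group should set (S)-C6 under catalyst control, and the γ-hydroxy ester lactonises on mild acid treatment.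

**Step 8**
Reactants: 14 (S)-5-(cyclopentenyl)-3-methylideneoxolan-2-one
Product: 15 cis-(3S,5S)-5-(cyclopentenyl)-3-methyloxolan-2-one (α-methyl-γ-lactone)
Conditions: H2 (1 atm), RhCl(PPh3)3 (5 mol %), benzene, rt
Reagents that add atoms: none
Why: Homogeneous hydrogenation with RhCl(PPh3)3 should reduce only the unhindered exocyclic methylene (the tetrasubstituted ring alkene and the allylic C–O bond are left alone), hydrogen adding anti to the C6 substituent to give mainly the cis lactone; C8 is destroyed later.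

**Step 9**
Reactants: 15 cis-(3S,5S)-5-(cyclopentenyl)-3-methyloxolan-2-one
Product: 16 (3S,5S)-5-(cyclopentenyl)-3-methyl-2-methylideneoxolane (Claisen precursor; C10=C9–O–C6–C5=C1)
Conditions: Cp2TiMe2, toluene, 70 °C, dark; filtration through basic alumina
Reagents that add atoms: dimethyltitanocene Cp2TiMe2, C[Ti](C)(C1C=CC=C1)C1C=CC=C1
Why: Petasis methylenation should convert the lactone carbonyl into the exocyclic enol ether under non-acidic conditions, without affecting the silyl ethers or the C6 centre.

**Step 10**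
Reactants: 16 (3S,5S)-5-(cyclopentenyl)-3-methyl-2-methylideneoxolane
Product: 17 hydroazulenone (bicyclo[5.3.0]dec-5-en-9-one core: C9 ketone; C5=C6; quaternary C1 with methyl on the lower face; C2 OTBS; C4 OTES/i-Pr; C8 methyl)
Conditions: toluene (0.01 M), Et3N (trace), 190 °C, sealed base-washed tube
Reagents that add atoms: none
Why: Heating 16 should trigger a concerted [3,3]-sigmatropic (Claisen) shift of the allyl vinyl ether C10=C9–O–C6–C5=C1, in which C10–C1 forms, C6–O breaks, C9 becomes the ketone and C5=C6 appears as the cis ring alkene. The closest known reaction is the ring-expanding Claisen rearrangement of 2-methylene-5-alkenyloxolanes (from lactone methylenation) to cyclohept-4-enones, including cases with a 2-methylcycloalkenyl terminus that create an angular methyl centre. The seven-membered ring closes by two-atom ring expansion of the oxacycle through a boat-like transition state imposed by the C7–C8 bridge, not by a separate cyclisation event. Quaternary C1 is set by the C6 stereocentre: only the rotamer with C7 s-cis to C1 can give the ring alkene, and in it C10 is delivered suprafacially to the cyclopentene face that carries the C6–O bond, which for (S)-C6 is the upper face, opposite the C2 and C4 siloxy groups. The step needs the exocyclic enol ether to survive until it rearranges, which base-washed glass, a trace of amine and the removal of titanium residues should secure, and it is driven by formation of the C=O bond.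

**Step 11**
Reactants: 17 hydroazulenone (C9 ketone; C5=C6)
Product: 18 C9 carbinol (C9 epimers; C5=C6 retained)
Conditions: NaBH4, MeOH, 0 °C
Reagents that add atoms: none
Why: Borohydride reduction masks C9 as a carbinol so that borane can be used on the alkene; both C9 epimers are usable because C9 is re-oxidised in step 17.

**Step 12**
Reactants: 18 C9 carbinol
Product: 19 C9 p-methoxybenzyl ether
Conditions: NaH, PMBCl, Bu4NI (cat.), THF/DMF, 0 °C → rt
Reagents that add atoms: 4-methoxybenzyl chloride, COc1ccc(CCl)cc1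
Why: Williamson etherification should give a PMB ether that survives borane, perborate and acylation and can later be removed oxidatively without touching silyl ethers or the ester.

**Step 13**
Reactants: 19 C9 p-methoxybenzyl ether
Product: 21 C6 alcohol (H5 and 6-OH on the upper face; trans ring fusion), via alkylborane 20 (not isolated)
Conditions: BH3·SMe2, THF, 0 °C → rt; then NaBO3·4H2O, THF/H2O, rt
Reagents that add atoms: sodium perborate, [Na+].[Na+].O[B-]1(O)OO[B-](O)(O)OO1
Why: Hydroboration–oxidation should add boron to the less substituted C6 and hydrogen to C5 in a syn fashion from the upper face, opposite the pseudoaxial C1 methyl and C4 siloxy group (the sense seen for Δ5-steroids with an angular methyl), which sets the trans ring fusion and the C6 carbinol together; oxidation proceeds with retention.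

**Step 14**
Reactants: 22 4-hydroxybenzoic acid
Product: 24 4-(tert-butyldimethylsilyloxy)benzoic acid, via silyl ester 23 (not isolated)
Conditions: TBSCl (2.2 equiv), imidazole, DMF, rt; then AcOH/THF/H2O, rt
Reagents that add atoms: tert-butyldimethylsilyl chloride, CC(C)(C)[Si](C)(C)Cl
Why: Bis-silylation followed by selective hydrolysis of the labile silyl ester should leave the acid-stable phenol silyl ether.

**Step 15**
Reactants: 21 C6 alcohol; 24 4-(tert-butyldimethylsilyloxy)benzoic acid
Product: 25 C6 4-(tert-butyldimethylsilyloxy)benzoate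
Conditions: DCC, DMAP, CH2Cl2, rt → 40 °C
Reagents that add atoms: none
Why: Steglich esterification (carbodiimide/DMAP) should acylate the single free hydroxyl with retention at C6.

**Step 16**
Reactants: 25 C6 4-(tert-butyldimethylsilyloxy)benzoate
Product: 26 C9 carbinol ester (C9 epimers)
Conditions: DDQ, CH2Cl2/pH 7 buffer, 0 °C
Reagents that add atoms: none
Why: DDQ should cleave the electron-rich PMB ether oxidatively while the siloxybenzoate and the silyl ethers remain intact.

**Step 17**
Reactants: 26 C9 carbinol ester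
Product: 27 C9 ketone ester
Conditions: Dess–Martin periodinane, CH2Cl2, rt
Reagents that add atoms: none
Why: Dess–Martin oxidation should restore the C9 ketone under neutral conditions compatible with the ester and silyl ethers.

**Step 18**
Reactants: 27 C9 ketone ester
Product: 29 silyl-protected enone (C7=C8–C9=O), via silyl enol ether 28 (not isolated)
Conditions: TMSOTf, Et3N, CH2Cl2, 0 °C → rt; then Pd(OAc)2, MeCN, rt
Reagents that add atoms: none
Why: Saegusa–Ito oxidation: the more substituted silyl enol ether (C8=C9) is palladated at C8 and β-hydride elimination toward C7 should give the ring enone, while the C10 side has no β-hydrogen (C1 is quaternary) so unsaturation can only enter at C7–C8.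

**Step 19**
Reactants: 29 silyl-protected enone
Product: 30 CNP0199397.1
Conditions: HF·pyridine, pyridine/THF, 0 °C → rt (polypropylene vessel)
Reagents that add atoms: none
Why: Fluoride-mediated global desilylation should cleave the aryl, secondary and tertiary silyl ethers in one operation under mildly acidic conditions that spare the aryl ester and the γ-acyloxy enone.

**Compound list**

In 10–16 and F5–F8 "cyclopentenyl" stands for the (3R,5R)-3-(tert-butyldimethylsilyloxy)-2-methyl-5-(propan-2-yl)-5-(triethylsilyloxy)cyclopent-1-en-1-yl group.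

1 | (S)-(+)-terpinen-4-ol, (S)-4-methyl-1-(propan-2-yl)cyclohex-3-en-1-ol | CC1=CC[C@](O)(C(C)C)CC1 | starting material
2 | (S)-terpinen-4-ol triethylsilyl ether | CC1=CC[C@](O[Si](CC)(CC)CC)(C(C)C)CC1 | intermediate
3 | (5R)-2-methyl-5-(propan-2-yl)-5-(triethylsilyloxy)cyclohex-2-en-1-ol, both C1 epimers | CC1=CC[C@](O[Si](CC)(CC)CC)(C(C)C)CC1O | intermediate
4 | (R)-2-methyl-5-(propan-2-yl)-5-(triethylsilyloxy)cyclohex-2-en-1-one | CC1=CC[C@](O[Si](CC)(CC)CC)(C(C)C)CC1=O | intermediate
5 | (1R,5R)-2-methyl-5-(propan-2-yl)-5-(triethylsilyloxy)cyclohex-2-en-1-ol, 1-OH cis to 5-OSiEt3 | CC1=CC[C@](O[Si](CC)(CC)CC)(C(C)C)C[C@H]1O | intermediate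
6 | (1R,5R)-1-(tert-butyldimethylsilyloxy)-2-methyl-5-(propan-2-yl)-5-(triethylsilyloxy)cyclohex-2-ene | CC1=CC[C@](O[Si](CC)(CC)CC)(C(C)C)C[C@H]1O[Si](C)(C)C(C)(C)C | intermediate
7 | secondary ozonide of 6 (1,2,4-trioxolane across the former C=C; ozonide carbons unassigned) | CC12OOC(O1)C[C@](O[Si](CC)(CC)CC)(C(C)C)C[C@H]2O[Si](C)(C)C(C)(C)C | intermediate
8 | (3S,5R)-5-(tert-butyldimethylsilyloxy)-6-oxo-3-(propan-2-yl)-3-(triethylsilyloxy)heptanal | CC(=O)[C@H](O[Si](C)(C)C(C)(C)C)C[C@@](O[Si](CC)(CC)CC)(C(C)C)CC=O | intermediate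
9 | aldol adduct, 2-hydroxy-2-methyl-3-(tert-butyldimethylsilyloxy)-5-(propan-2-yl)-5-(triethylsilyloxy)cyclopentane-1-carbaldehyde (two new centres unassigned) | O=CC1C(C)(O)[C@H](O[Si](C)(C)C(C)(C)C)C[C@@]1(O[Si](CC)(CC)CC)C(C)C | intermediate
10 | (3R,5R)-3-(tert-butyldimethylsilyloxy)-2-methyl-5-(propan-2-yl)-5-(triethylsilyloxy)cyclopent-1-ene-1-carbaldehyde | O=CC1=C(C)[C@H](O[Si](C)(C)C(C)(C)C)C[C@@]1(O[Si](CC)(CC)CC)C(C)C | intermediate
11 | ethyl 2-(bromomethyl)acrylate | C=C(CBr)C(=O)OCC | starting material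
12 | ethyl (S)-4-(cyclopentenyl)-2-methylidene-4-(trimethylsilyloxy)butanoate | CCOC(=O)C(=C)C[C@H](O[Si](C)(C)C)C1=C(C)[C@H](O[Si](C)(C)C(C)(C)C)C[C@@]1(O[Si](CC)(CC)CC)C(C)C | intermediate
13 | ethyl (S)-4-(cyclopentenyl)-4-hydroxy-2-methylidenebutanoate | CCOC(=O)C(=C)C[C@H](O)C1=C(C)[C@H](O[Si](C)(C)C(C)(C)C)C[C@@]1(O[Si](CC)(CC)CC)C(C)C | intermediate
14 | (S)-5-(cyclopentenyl)-3-methylideneoxolan-2-one | C=C1C[C@H](OC1=O)C2=C(C)[C@H](O[Si](C)(C)C(C)(C)C)C[C@@]2(O[Si](CC)(CC)CC)C(C)C | intermediate
15 | cis-(3S,5S)-5-(cyclopentenyl)-3-methyloxolan-2-one | C[C@H]1C[C@H](OC1=O)C2=C(C)[C@H](O[Si](C)(C)C(C)(C)C)C[C@@]2(O[Si](CC)(CC)CC)C(C)C | intermediate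
16 | (3S,5S)-5-(cyclopentenyl)-3-methyl-2-methylideneoxolane | C=C1O[C@@H](C[C@@H]1C)C2=C(C)[C@H](O[Si](C)(C)C(C)(C)C)C[C@@]2(O[Si](CC)(CC)CC)C(C)C | intermediate
17 | hydroazulenone: C9 ketone, C5=C6, C1 methyl (lower face), C2 OTBS, C4 OTES/i-Pr, C8 methyl | C[C@H]1CC=C2[C@@](C)(CC1=O)[C@H](O[Si](C)(C)C(C)(C)C)C[C@@]2(O[Si](CC)(CC)CC)C(C)C | intermediate
18 | C9 carbinol of 17 (C9 epimers) | C[C@H]1CC=C2[C@@](C)(CC1O)[C@H](O[Si](C)(C)C(C)(C)C)C[C@@]2(O[Si](CC)(CC)CC)C(C)C | intermediate
19 | C9 p-methoxybenzyl ether of 18 | C[C@H]1CC=C2[C@@](C)(CC1OCc3ccc(OC)cc3)[C@H](O[Si](C)(C)C(C)(C)C)C[C@@]2(O[Si](CC)(CC)CC)C(C)C | intermediate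
20 | C6 alkylborane (boron on C6 and H on C5, both on the upper face) | C[C@H]1C[C@H](B)[C@@H]2[C@@](C)(CC1OCc3ccc(OC)cc3)[C@H](O[Si](C)(C)C(C)(C)C)C[C@@]2(O[Si](CC)(CC)CC)C(C)C | intermediate
21 | C6 alcohol: trans-fused, H5 and 6-OH on the upper face, C9 OPMB | C[C@H]1C[C@H](O)[C@@H]2[C@@](C)(CC1OCc3ccc(OC)cc3)[C@H](O[Si](C)(C)C(C)(C)C)C[C@@]2(O[Si](CC)(CC)CC)C(C)C | intermediate
22 | 4-hydroxybenzoic acid | O=C(O)c1ccc(O)cc1 | starting material
23 | tert-butyldimethylsilyl 4-(tert-butyldimethylsilyloxy)benzoate | CC(C)(C)[Si](C)(C)OC(=O)c1ccc(O[Si](C)(C)C(C)(C)C)cc1 | intermediate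
24 | 4-(tert-butyldimethylsilyloxy)benzoic acid | O=C(O)c1ccc(O[Si](C)(C)C(C)(C)C)cc1 | intermediate
25 | C6 4-(tert-butyldimethylsilyloxy)benzoate of 21 | C[C@H]1C[C@H](OC(=O)c3ccc(O[Si](C)(C)C(C)(C)C)cc3)[C@@H]2[C@@](C)(CC1OCc4ccc(OC)cc4)[C@H](O[Si](C)(C)C(C)(C)C)C[C@@]2(O[Si](CC)(CC)CC)C(C)C | intermediate
26 | C9 carbinol ester (PMB removed; C9 epimers) | C[C@H]1C[C@H](OC(=O)c3ccc(O[Si](C)(C)C(C)(C)C)cc3)[C@@H]2[C@@](C)(CC1O)[C@H](O[Si](C)(C)C(C)(C)C)C[C@@]2(O[Si](CC)(CC)CC)C(C)C | intermediate
27 | C9 ketone ester | C[C@H]1C[C@H](OC(=O)c3ccc(O[Si](C)(C)C(C)(C)C)cc3)[C@@H]2[C@@](C)(CC1=O)[C@H](O[Si](C)(C)C(C)(C)C)C[C@@]2(O[Si](CC)(CC)CC)C(C)C | intermediate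
28 | C8=C9 trimethylsilyl enol ether of 27 | CC=1C[C@H](OC(=O)c3ccc(O[Si](C)(C)C(C)(C)C)cc3)[C@@H]2[C@@](C)(CC=1O[Si](C)(C)C)[C@H](O[Si](C)(C)C(C)(C)C)C[C@@]2(O[Si](CC)(CC)CC)C(C)C | intermediate
29 | tris-silyl-protected enone (C7=C8–C9=O) | CC1=C[C@H](OC(=O)c3ccc(O[Si](C)(C)C(C)(C)C)cc3)[C@@H]2[C@@](C)(CC1=O)[C@H](O[Si](C)(C)C(C)(C)C)C[C@@]2(O[Si](CC)(CC)CC)C(C)C | intermediate
30 | CNP0199397.1 | CC1=C[C@H](OC(=O)c2ccc(O)cc2)[C@@H]2[C@@](C)(CC1=O)[C@H](O)C[C@@]2(O)C(C)C | target

**Step count and risks**

Total: 19 steps. Longest linear sequence: 18 steps (1 → 30 through steps 1–13 and 15–19); step 14 is a one-step side branch.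

Most likely to fail:

1. Step 13. The borane may also add to the lower face (poor facial selectivity of the syn addition), because the C4 isopropyl group sits on the upper face; that would give the cis-fused C5/C6 epimer. The fallback sets out from ketone 17 and separates the two stereochemical events. Hydrogen-atom-transfer hydrogenation of C5=C6 (Mn(dpm)3, PhSiH3, t-BuOOH, i-PrOH) should reduce the tertiary C5 radical to the more stable trans ring fusion and give the trans-fused saturated ketone F1. Dehydrogenation with IBX (DMSO, 70 °C) gives the C7=C8 enone F2, and TMSOTf/Et3N the through-conjugated dienol trimethylsilyl ether F3. mCPBA (vinylogous Rubottom oxidation) should hydroxylate C6 from the side of H5 to give the γ-hydroxy enone F4. Steglich esterification of F4 with 24 returns to the route at 29; should the C6 epimer form instead, Mitsunobu esterification with 24 inverts it to the same 29.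

2. Step 10. The exocyclic enol ether double bond may migrate into the ring (to the tetrasubstituted dihydrofuran) under traces of acid or titanium residues before the sigmatropic shift, and the shift itself is slowed by the tetrasubstituted terminus. The fallback sets out from lactone 15 and makes the enol ether under basic conditions in the rearrangement pot. Reduction with i-Bu2AlH (CH2Cl2, −78 °C) gives the lactol F5, and homologation with the Ohira–Bestmann reagent (K2CO3, MeOH) gives the alkynol F6. Heating F6 with MeLi (10 mol %) in phenetole at 185 °C lets the alkoxide close 5-exo-dig onto the alkyne to form 16 in situ, which rearranges in the same flask; the sequence returns to the route at 17.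

3. Step 7. Catalyst control may be insufficient at the hindered, doubly flanked formyl group (low diastereoselectivity at C6, which would erode the configuration of C1 after the Claisen step), or the addition may be sluggish. The fallback sets out from aldehyde 10 and uses a stoichiometric chiral reagent. Brown methallylation with (−)-Ipc2B(2-methylallyl) (from (−)-Ipc2BOMe and 2-methylallylmagnesium chloride; Et2O, −78 °C; NaOH/H2O2), which adds to the Si face, gives the homoallylic alcohol F7. Hydroboration with 9-BBN and oxidation (NaOH/H2O2) gives the 1,4-diol F8 (C8 epimers), and oxidative lactonisation (TEMPO cat., PhI(OAc)2, CH2Cl2) returns to the route at 15, accompanied by its inconsequential C8 epimer.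

**Further compounds**

F1 | step 13 | trans-fused saturated C9 ketone (H5 on the upper face) | C[C@H]1CC[C@@H]2[C@@](C)(CC1=O)[C@H](O[Si](C)(C)C(C)(C)C)C[C@@]2(O[Si](CC)(CC)CC)C(C)C
F2 | step 13 | C7=C8 enone without C6 oxygen | CC1=CC[C@@H]2[C@@](C)(CC1=O)[C@H](O[Si](C)(C)C(C)(C)C)C[C@@]2(O[Si](CC)(CC)CC)C(C)C
F3 | step 13 | dienol trimethylsilyl ether (C9(OTMS)=C8, C7=C6) | CC=1C=C[C@@H]2[C@@](C)(CC=1O[Si](C)(C)C)[C@H](O[Si](C)(C)C(C)(C)C)C[C@@]2(O[Si](CC)(CC)CC)C(C)C
F4 | step 13 | γ-hydroxy enone (6-OH on the upper face) | CC1=C[C@H](O)[C@@H]2[C@@](C)(CC1=O)[C@H](O[Si](C)(C)C(C)(C)C)C[C@@]2(O[Si](CC)(CC)CC)C(C)C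
F5 | step 10 | lactol of 15 (anomeric centre unassigned) | C[C@H]1C[C@H](OC1O)C2=C(C)[C@H](O[Si](C)(C)C(C)(C)C)C[C@@]2(O[Si](CC)(CC)CC)C(C)C
F6 | step 10 | (1S,3S)-1-(cyclopentenyl)-3-methylpent-4-yn-1-ol | C#C[C@@H](C)C[C@H](O)C1=C(C)[C@H](O[Si](C)(C)C(C)(C)C)C[C@@]1(O[Si](CC)(CC)CC)C(C)C
F7 | step 7 | (S)-1-(cyclopentenyl)-3-methylbut-3-en-1-ol | CC(=C)C[C@H](O)C1=C(C)[C@H](O[Si](C)(C)C(C)(C)C)C[C@@]1(O[Si](CC)(CC)CC)C(C)C
F8 | step 7 | (4S)-4-(cyclopentenyl)-2-methylbutane-1,4-diol (C2 epimers) | OCC(C)C[C@H](O)C1=C(C)[C@H](O[Si](C)(C)C(C)(C)C)C[C@@]1(O[Si](CC)(CC)CC)C(C)C
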